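**Plan**

1. Labels: in the 1,4-epoxytetrahydronaphthalene core, C1 is the bridgehead carrying the 2,6-dihydroxyphenyl ring, C4 the bridgehead CH, C2 (next to C1) and C3 the carbons between them, O8 the phenolic oxygen peri to C1; Cα is the C(OH)CO2Me carbon.
2. Cuts: Cα–CO2Me (ketone plus a one-carbon nucleophile); C3–Cα and C2–chromone C-2 together (cyclopentene ring, by isomerisation of an aryl ester); the ester C–O bond; C1–C8a and C4–C4a (aryne plus furan); the aryl–furan bond.
3. Forward: two benzene building blocks and a furan give the 7-oxabenzonorbornadiene by a silicon-tethered intramolecular aryne–furan Diels–Alder reaction; resolution; esterification with a chromone-3-carboxylic acid; the key step closes the cyclopentenone onto the chromone; the ester carbon is added; all silyl groups fall in one step.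
4. Enabling feature: the 2,6-dihydroxyphenyl ring on C1. One of its phenolic oxygens lies beside the exo face of C2 of the strained C2=C3 bond, so as the ester oxygen it holds nickel on C2 and sends the acyl carbon to C3; the second oxygen is tied to O8 through silicon, which keeps the ring in this orientation.
5. Stereochemistry: C1/C4 relative configuration is fixed by the bicycle and the absolute configuration by resolution as a menthyl carbonate; C2/C3 by exo syn addition; Cα by attack on the ketone from the face of H-3.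

Key step: step 16

Remark: 16 is formed as a racemate and its SMILES shows the (1S,4R) enantiomer; step 8 converts both enantiomers into diastereomeric carbonates, only the carbonate of the (1S,4R) enantiomer (17) is carried on, and step 9 returns that enantiomer as 18. Exo means the side of the oxygen bridge.

**Step 1**
Reactants: 1 4-bromo-2-methylphenol; 2 4-bromo-2-methylbutan-2-ol
Product: 3 4-(4-bromo-2-methylphenoxy)-2-methylbutan-2-ol
Conditions: K2CO3, DMF, 70 °C
Reagents that add atoms: none
Why: Williamson ether synthesis; the phenoxide displaces the primary bromide and the tertiary alcohol stays free.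

**Step 2**
Reactants: 3
Product: 4 [4-(4-bromo-2-methylphenoxy)-2-methylbutan-2-yl]oxy(triethyl)silane
Conditions: TESOTf, 2,6-lutidine, CH2Cl2, −78 → 0 °C
Reagents that add atoms: triethylsilyl trifluoromethanesulfonate, CC[Si](CC)(CC)OS(=O)(=O)C(F)(F)F
Why: Silylation of the tertiary alcohol, needed because a free alkoxide could add to the aryne of step 7.

**Step 3**
Reactants: 4
Product: 7 3-methyl-4-{3-methyl-3-[(triethylsilyl)oxy]butoxy}phenol, via aryllithium 5 (not isolated), via dimethyl arylboronate 6 (not isolated)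
Conditions: n-BuLi, THF, −78 °C; B(OMe)3; then H2O2, aq. NaOH, 0 °C → rt
Reagents that add atoms: hydrogen peroxide, OO (trimethyl borate, COB(OC)OC, puts boron into intermediate 6 only)
Why: Bromine–lithium exchange, borylation and oxidative C–B cleavage (ipso-hydroxylation) should turn the aryl bromide into the phenol without touching the silyl ether.

**Step 4**
Reactants: 7
Product: 8 2-bromo-5-methyl-4-{3-methyl-3-[(triethylsilyl)oxy]butoxy}phenol
Conditions: NBS, CH2Cl2, −20 → 0 °C
Reagents that add atoms: N-bromosuccinimide, O=C1CCC(=O)N1Br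
Why: Electrophilic aromatic bromination ortho to the free OH; of the two ortho positions, the one para to the methyl group and not flanked by it should react.

**Step 5**
Reactants: 9 2-bromobenzene-1,3-diol; 10 furan-2-ylboronic acid
Product: 11 2-(furan-2-yl)benzene-1,3-diol
Conditions: Pd(OAc)2 (2 mol %), SPhos (4 mol %), K3PO4, 1,4-dioxane/H2O, 60 °C
Reagents that add atoms: none
Why: Suzuki–Miyaura coupling; a dialkylbiarylphosphine ligand tolerates the doubly ortho-substituted bromide and the free phenols.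

**Step 6**
Reactants: 8; 11
Product: 13 3-{[(2-bromo-5-methyl-4-{3-methyl-3-[(triethylsilyl)oxy]butoxy}phenoxy)di(propan-2-yl)silyl]oxy}-2-(furan-2-yl)phenol, via chlorosilane 12 (not isolated)
Conditions: i-Pr2SiCl2 (3 equiv), Et3N, CH2Cl2, 0 °C, excess silane removed in vacuo; then 11 (3 equiv), imidazole, DMF, 0 °C → rt
Reagents that add atoms: dichlorodi(propan-2-yl)silane, CC(C)[Si](Cl)(Cl)C(C)C
Why: Stepwise silyl ether formation with a dichlorosilane gives the unsymmetrical bis(aryloxy)silane; the two OH groups of 11 are equivalent and its excess limits double silylation.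

**Step 7**
Reactants: 13
Product: 16 racemic 1-aryl-1,4-dihydro-1,4-epoxynaphthalene: C1 carries a 2-hydroxy-6-silyloxyphenyl group whose silyloxy oxygen is joined to O8 by Si(i-Pr)2 (eight-membered ring); C5 carries the 3-methyl-3-(triethylsilyloxy)butoxy group and C6 the methyl group, via dilithio species 14 (not isolated), via aryne 15 (not isolated)
Conditions: LiTMP (2.4 equiv), THF (0.01 M), −78 → −10 °C; aq. NH4Cl
Reagents that add atoms: none
Why: Ortho-lithiation between Br and the alkoxy group, loss of LiBr and intramolecular aryne–furan Diels–Alder reaction; the O–Si–O tether can only bring the aryne carbon next to the silyloxy group onto the aryl-bearing furan carbon, which fixes the regiochemistry, and C1 and C4 are formed together with their relative configuration set by the bicycle.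

**Step 8**
Reactants: 16
Product: 17 (1R,2S,5R)-menthyl carbonate of the free phenol of (1S,4R)-16
Conditions: (−)-menthyl chloroformate, Et3N, DMAP (cat.), CH2Cl2, 0 °C → rt; the two diastereomeric carbonates are separated by chromatography or crystallisation
Reagents that add atoms: (1R,2S,5R)-menthyl chloroformate, CC(C)[C@@H]1CC[C@@H](C)C[C@H]1OC(Cl)=O
Why: Classical resolution; acylation with an enantiopure chloroformate gives diastereomeric carbonates that differ right next to the C1 stereocentre and should be separable, which fixes the absolute configuration.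

**Step 9**
Reactants: 17
Product: 18 (1S,4R) enantiomer of 16
Conditions: n-BuNH2 (5 equiv), THF, rt
Reagents that add atoms: none
Why: Aminolysis of the aryl carbonate; the amine expels the better leaving group (aryloxide) and leaves the hindered silyl ethers alone.

**Step 10**
Reactants: 19 1-(2,4,6-trihydroxyphenyl)ethan-1-one
Product: 20 4-acetyl-3,5-dihydroxyphenyl trifluoromethanesulfonate
Conditions: PhNTf2 (1.0 equiv), K2CO3, acetone, 0 °C → rt
Reagents that add atoms: N-phenylbis(trifluoromethanesulfonimide), O=S(=O)(N(c1ccccc1)S(=O)(=O)C(F)(F)F)C(F)(F)F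
Why: Selective sulfonylation; the 4-OH, para to the acetyl group and not hydrogen-bonded to it, is the most acidic.

**Step 11**
Reactants: 20
Product: 21 3-formyl-5-hydroxy-4-oxo-4H-chromen-7-yl trifluoromethanesulfonate
Conditions: POCl3, DMF, 0 → 50 °C; then aq. NaOAc
Reagents that add atoms: N,N-dimethylformamide, CN(C)C=O (two carbons); water, O
Why: Vilsmeier–Haack chromone synthesis: double formylation of the methyl ketone and ring closure by a phenol give the 3-formylchromone; the two ortho OH groups are equivalent and the triflate deactivates the ring towards nuclear formylation.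

**Step 12**
Reactants: 21
Product: 22 5-hydroxy-7-(hydroxymethyl)-4-oxo-4H-chromene-3-carbaldehyde
Conditions: Bu3SnCH2OH, Pd(PPh3)4 (5 mol %), LiCl, 1,4-dioxane, 90 °C
Reagents that add atoms: (tributylstannyl)methanol, CCCC[Sn](CO)(CCCC)CCCC
Why: Stille coupling of the electron-poor aryl triflate with the hydroxymethylstannane under neutral conditions that the aldehyde tolerates.

**Step 13**
Reactants: 22
Product: 23 5-[(tert-butyldimethylsilyl)oxy]-7-{[(tert-butyldimethylsilyl)oxy]methyl}-4-oxo-4H-chromene-3-carbaldehyde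
Conditions: TBSOTf (2.4 equiv), 2,6-lutidine, CH2Cl2, −40 → 0 °C
Reagents that add atoms: tert-butyldimethylsilyl trifluoromethanesulfonate, CC(C)(C)[Si](C)(C)OS(=O)(=O)C(F)(F)F
Why: Silylation of the primary alcohol and the chelated phenol with a silyl triflate and a hindered base, since nucleophilic amines would open the 3-formylchromone.

**Step 14**
Reactants: 23
Product: 24 5-[(tert-butyldimethylsilyl)oxy]-7-{[(tert-butyldimethylsilyl)oxy]methyl}-4-oxo-4H-chromene-3-carboxylic acid
Conditions: NaClO2, NaH2PO4, 2-methylbut-2-ene, t-BuOH/THF/H2O, 0 °C → rt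
Reagents that add atoms: sodium chlorite, [Na+].[O-]Cl=O
Why: Pinnick oxidation of the aldehyde; the buffered medium should keep both silyl ethers.

**Step 15**
Reactants: 24; 18
Product: 26 ester of acid 24 with the free phenol of 18, via acid chloride 25 (not isolated)
Conditions: 1-chloro-N,N,2-trimethylprop-1-en-1-amine, CH2Cl2, 0 °C; then 18, Et3N, DMAP (10 mol %), CH2Cl2, 0 °C → rt
Reagents that add atoms: 1-chloro-N,N,2-trimethylprop-1-en-1-amine, CC(C)=C(Cl)N(C)C (chlorine in intermediate 25 only)
Why: Acid chloride formation under neutral conditions followed by esterification of the hindered phenol; no stereocentre is touched.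

**Step 16**
Reactants: 26
Product: 27 exo-fused cyclopenta[b]chromene-1,9-dione: Cα is a ketone bonded to C3 and to chromone C-3, chromone C-2 is bonded to C2, H-2 and H-3 are endo and cis, and the aryl group on C1 carries a free OH
Conditions: Ni(cod)2 (10 mol %), 1,2-bis(dicyclohexylphosphino)ethane (12 mol %), toluene, 80 °C
Reagents that add atoms: none
Why: Proposed new method: zerovalent nickel should insert into the C(acyl)–O bond of the aryl ester to give an acyl(aryloxy)nickel species whose aryloxide ligand holds the metal over the exo face of C2=C3; syn insertion then puts the acyl carbon on C3 and nickel on C2, the aryloxide takes the proton of chromone C-2 (concerted metalation–deprotonation) to form a six-membered nickelacycle, and C(sp3)–C(sp2) reductive elimination closes the ring and returns zerovalent nickel, so the step is an isomerisation. The closest known reaction types are nickel-catalysed C–H/C–O coupling of azoles with aryl esters (acyl C–O insertion followed by C–H nickelation) and nickel- or palladium-catalysed carboacylation of norbornene through acyl C–N or C–O activation. The cyclopentenone ring (C2, C3, Cα, chromone C-3, chromone C-2) is closed first by an intramolecular acylnickelation within a six-membered aryloxide chelate and then by reductive elimination from the six-membered nickelacycle. The new stereocentres C2 and C3 are set by one syn addition to the exo face of the strained alkene, so both new bonds are exo and cis, and the absolute configuration comes from 18. The step needs the acyl group on C3 and chromone C-2 on C2; this is secured because nickel stays bound to the oxygen of the aryl ring on C1, which reaches only C2, while the Si(i-Pr)2 bridge to O8 keeps that oxygen over the exo face. The intramolecular insertion at 80 °C should outrun decarbonylation of the acylnickel and β-oxygen elimination.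

**Step 17**
Reactants: 27
Product: 28 tertiary alcohol from addition of a 1-methoxyethenyl group to the Cα ketone of 27; the OH is cis to the C3–C4 bond
Conditions: methyl vinyl ether, t-BuLi, THF, −78 → 0 °C; CeCl3, THF, −78 °C; then 27 (reagent 3 equiv), −78 °C; pH 7 buffer
Reagents that add atoms: 1-methoxyethenyllithium, [Li]C(=C)OC (made in the flask from methyl vinyl ether, COC=C)
Why: 1,2-Addition of an organocerium acyl-anion equivalent, whose low basicity avoids enolisation towards C3 (which would open the oxygen bridge), to the cyclopentenone carbonyl, the more reactive of the two vinylogous-ester carbonyls; attack on the convex face, the side of H-3, puts the new carbon cis to H-3 and the OH cis to C4 as in the target.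

**Step 18**
Reactants: 28
Product: 30 methyl ester of the fully silylated target, via primary ozonide 29 (not isolated)
Conditions: O3, CH2Cl2/MeOH (5:1), −78 °C, Sudan Red 7B end point; then Me2S, −78 °C → rt
Reagents that add atoms: ozone, [O-][O+]=O
Why: Ozonolysis; the enol ether C=C reacts much faster than the arenes and the chromone, and cleavage of a 1-alkoxyalkene gives the methyl ester directly, without touching Cα.

**Step 19**
Reactants: 30
Product: 31 aspergichromone A
Conditions: HF·pyridine, pyridine, THF, 0 °C → rt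
Reagents that add atoms: none
Why: Global desilylation; fluoride cleaves the silylene bridge, the triethylsilyl ether and both tert-butyldimethylsilyl ethers, and the pyridine buffer should prevent ionisation at Cα and C1.

**Compound list**

1 | 4-bromo-2-methylphenol | Cc1cc(Br)ccc1O | starting material
2 | 4-bromo-2-methylbutan-2-ol | CC(C)(O)CCBr | starting material
3 | 4-(4-bromo-2-methylphenoxy)-2-methylbutan-2-ol | Cc1cc(Br)ccc1OCCC(C)(C)O | intermediate
4 | [4-(4-bromo-2-methylphenoxy)-2-methylbutan-2-yl]oxy(triethyl)silane | Cc1cc(Br)ccc1OCCC(C)(C)O[Si](CC)(CC)CC | intermediate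
5 | aryllithium from 4 (Li in place of Br) | Cc1cc([Li])ccc1OCCC(C)(C)O[Si](CC)(CC)CC | intermediate
6 | dimethyl (3-methyl-4-{3-methyl-3-[(triethylsilyl)oxy]butoxy}phenyl)boronate | COB(OC)c1ccc(OCCC(C)(C)O[Si](CC)(CC)CC)c(C)c1 | intermediate
7 | 3-methyl-4-{3-methyl-3-[(triethylsilyl)oxy]butoxy}phenol | Cc1cc(O)ccc1OCCC(C)(C)O[Si](CC)(CC)CC | intermediate
8 | 2-bromo-5-methyl-4-{3-methyl-3-[(triethylsilyl)oxy]butoxy}phenol | Cc1cc(O)c(Br)cc1OCCC(C)(C)O[Si](CC)(CC)CC | intermediate
9 | 2-bromobenzene-1,3-diol | Oc1cccc(O)c1Br | starting material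
10 | furan-2-ylboronic acid | OB(O)c1ccco1 | starting material
11 | 2-(furan-2-yl)benzene-1,3-diol | Oc1cccc(O)c1-c1ccco1 | intermediate
12 | (2-bromo-5-methyl-4-{3-methyl-3-[(triethylsilyl)oxy]butoxy}phenoxy)(chloro)di(propan-2-yl)silane | Cc1cc(O[Si](Cl)(C(C)C)C(C)C)c(Br)cc1OCCC(C)(C)O[Si](CC)(CC)CC | intermediate
13 | 3-{[(2-bromo-5-methyl-4-{3-methyl-3-[(triethylsilyl)oxy]butoxy}phenoxy)di(propan-2-yl)silyl]oxy}-2-(furan-2-yl)phenol | Cc1cc(O[Si](Oc2cccc(O)c2-c2ccco2)(C(C)C)C(C)C)c(Br)cc1OCCC(C)(C)O[Si](CC)(CC)CC | intermediate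
14 | dilithio derivative of 13 (lithium phenoxide; aryllithium between Br and the alkoxy group) | Cc1cc(O[Si](Oc2cccc(O[Li])c2-c2ccco2)(C(C)C)C(C)C)c(Br)c([Li])c1OCCC(C)(C)O[Si](CC)(CC)CC | intermediate
15 | aryne from 14 (lithium phenoxide) | CC1=C(OCCC(C)(C)O[Si](CC)(CC)CC)C#CC(O[Si](Oc2cccc(O[Li])c2-c2ccco2)(C(C)C)C(C)C)=C1 | intermediate
16 | racemic silylene-bridged 1-(2-hydroxy-6-silyloxyphenyl)-6-methyl-5-{3-methyl-3-[(triethylsilyl)oxy]butoxy}-1,4-dihydro-1,4-epoxynaphthalene, O8 and the aryl oxygen joined by Si(i-Pr)2; (1S,4R) enantiomer drawn | C1=C[C@H]2O[C@]1(c1c(O)cccc1O[Si]3(C(C)C)C(C)C)c1c(O3)cc(C)c(OCCC(C)(C)O[Si](CC)(CC)CC)c12 | intermediate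
17 | (1R,2S,5R)-menthyl carbonate of (1S,4R)-16 | C1=C[C@H]2O[C@]1(c1c(OC(=O)O[C@H]3[C@H](C(C)C)CC[C@@H](C)C3)cccc1O[Si]3(C(C)C)C(C)C)c1c(O3)cc(C)c(OCCC(C)(C)O[Si](CC)(CC)CC)c12 | intermediate
18 | (1S,4R) enantiomer of 16 | C1=C[C@H]2O[C@]1(c1c(O)cccc1O[Si]3(C(C)C)C(C)C)c1c(O3)cc(C)c(OCCC(C)(C)O[Si](CC)(CC)CC)c12 | intermediate
19 | 1-(2,4,6-trihydroxyphenyl)ethan-1-one | CC(=O)c1c(O)cc(O)cc1O | starting material
20 | 4-acetyl-3,5-dihydroxyphenyl trifluoromethanesulfonate | CC(=O)c1c(O)cc(OS(=O)(=O)C(F)(F)F)cc1O | intermediate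
21 | 3-formyl-5-hydroxy-4-oxo-4H-chromen-7-yl trifluoromethanesulfonate | O=Cc1coc2cc(OS(=O)(=O)C(F)(F)F)cc(O)c2c1=O | intermediate
22 | 5-hydroxy-7-(hydroxymethyl)-4-oxo-4H-chromene-3-carbaldehyde | O=Cc1coc2cc(CO)cc(O)c2c1=O | intermediate
23 | 5-[(tert-butyldimethylsilyl)oxy]-7-{[(tert-butyldimethylsilyl)oxy]methyl}-4-oxo-4H-chromene-3-carbaldehyde | O=Cc1coc2cc(CO[Si](C)(C)C(C)(C)C)cc(O[Si](C)(C)C(C)(C)C)c2c1=O | intermediate
24 | 5-[(tert-butyldimethylsilyl)oxy]-7-{[(tert-butyldimethylsilyl)oxy]methyl}-4-oxo-4H-chromene-3-carboxylic acid | O=C(O)c1coc2cc(CO[Si](C)(C)C(C)(C)C)cc(O[Si](C)(C)C(C)(C)C)c2c1=O | intermediate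
25 | acid chloride of 24 | O=C(Cl)c1coc2cc(CO[Si](C)(C)C(C)(C)C)cc(O[Si](C)(C)C(C)(C)C)c2c1=O | intermediate
26 | aryl ester of 24 with the free phenol of 18 | C1=C[C@H]2O[C@]1(c1c(OC(=O)c3coc4cc(CO[Si](C)(C)C(C)(C)C)cc(O[Si](C)(C)C(C)(C)C)c4c3=O)cccc1O[Si]3(C(C)C)C(C)C)c1c(O3)cc(C)c(OCCC(C)(C)O[Si](CC)(CC)CC)c12 | intermediate
27 | exo-fused cyclopenta[b]chromene-1,9-dione with Cα as ketone and a free phenol on the C1 aryl ring | O=C1c2c(oc3cc(CO[Si](C)(C)C(C)(C)C)cc(O[Si](C)(C)C(C)(C)C)c3c2=O)[C@H]2[C@@H]1[C@H]1O[C@]2(c2c(O)cccc2O[Si]3(C(C)C)C(C)C)c2c(O3)cc(C)c(OCCC(C)(C)O[Si](CC)(CC)CC)c21 | intermediate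
28 | 1-methoxyethenyl carbinol at Cα, OH cis to C4 | C=C(OC)[C@@]1(O)c2c(oc3cc(CO[Si](C)(C)C(C)(C)C)cc(O[Si](C)(C)C(C)(C)C)c3c2=O)[C@H]2[C@@H]1[C@H]1O[C@]2(c2c(O)cccc2O[Si]3(C(C)C)C(C)C)c2c(O3)cc(C)c(OCCC(C)(C)O[Si](CC)(CC)CC)c21 | intermediate
29 | primary ozonide (1,2,3-trioxolane) of 28 | COC3(COOO3)[C@@]1(O)c2c(oc3cc(CO[Si](C)(C)C(C)(C)C)cc(O[Si](C)(C)C(C)(C)C)c3c2=O)[C@H]2[C@@H]1[C@H]1O[C@]2(c2c(O)cccc2O[Si]3(C(C)C)C(C)C)c2c(O3)cc(C)c(OCCC(C)(C)O[Si](CC)(CC)CC)c21 | intermediate
30 | silylated aspergichromone A (Si(i-Pr)2 bridge, one triethylsilyl and two tert-butyldimethylsilyl ethers) | COC(=O)[C@@]1(O)c2c(oc3cc(CO[Si](C)(C)C(C)(C)C)cc(O[Si](C)(C)C(C)(C)C)c3c2=O)[C@H]2[C@@H]1[C@H]1O[C@]2(c2c(O)cccc2O[Si]3(C(C)C)C(C)C)c2c(O3)cc(C)c(OCCC(C)(C)O[Si](CC)(CC)CC)c21 | intermediate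
31 | aspergichromone A | COC(=O)[C@@]1(O)c2c(oc3cc(CO)cc(O)c3c2=O)[C@H]2[C@@H]1[C@H]1O[C@]2(c2c(O)cccc2O)c2c(O)cc(C)c(OCCC(C)(C)O)c21 | target

**Step count and risks**

Total step count: 19. Longest linear sequence: 13 (steps 1–4, 6–9, 15–19).

Steps most likely to fail:

Step 16. Oxidative addition into the hindered aryl ester may be slow, the acylnickel may lose CO, the alkylnickel on C2 may open the oxygen bridge by β-oxygen elimination, or the C–H nickelation may not take place. Fallback from 18 to 27, keeping the same oxygen as a tether but using a Pauson–Khand reaction: 18 is vinylated with trichloroethylene (K2CO3, DMF) to the 1,2-dichloroethenyl ether F1; n-BuLi (2.2 equiv, THF, −78 °C) gives the lithium aryloxyacetylide F2 (not isolated). This adds to 2,6-bis[(tert-butyldimethylsilyl)oxy]-4-{[(tert-butyldimethylsilyl)oxy]methyl}benzaldehyde F5, which is made from commercial 2,4,6-trihydroxybenzaldehyde through the 4-triflate F3 and 2,6-dihydroxy-4-(hydroxymethyl)benzaldehyde F4 by the methods of steps 10, 12 and 13. The resulting propargylic alcohol F6 is oxidised with MnO2 to the ynone F7. The intramolecular Pauson–Khand reaction ([Rh(CO)2Cl]2 5 mol %, CO 1 atm, toluene, 90 °C) joins the oxygen-bearing alkyne carbon to C2 through a six-membered ring and CO to C3, giving the 3-aryloxycyclopentenone F8. One equivalent of TBAF/AcOH frees one of the two equivalent phenols of the aroyl group, which adds to the β-carbon and expels the tether aryloxide (addition–elimination), closing the pyranone and giving 27.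

Step 7. Lithiation may occur at other sites, the amide base may attack silicon, or the tethered cycloaddition may be slower than intermolecular trapping of the aryne. Fallback from 8 and 11 to 16, with an untethered cycloaddition and the bridge put on afterwards: 8 is silylated to its tert-butyldimethylsilyl ether F9 and 11 to the bis(silyl ether) F10. LiTMP with F9 and excess F10 (THF, −78 → 0 °C) gives the cycloadduct F11 together with its regioisomer F12, which is removed by chromatography. K2CO3 in MeOH cleaves the three aryl silyl ethers to the triol F13, and i-Pr2SiCl2 with imidazole at high dilution bridges O8 and the neighbouring aryl oxygen to give 16.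

Step 18. Ozone may over-oxidise the free phenol and the electron-rich rings before the enol ether is consumed. Fallback from 27 to 30 without ozone: tris(methylthio)methyllithium (from tris(methylthio)methane and n-BuLi, THF, −78 °C) adds to the Cα ketone of 27 from the same face to give the orthothioester F14, and HgCl2/HgO in MeOH/H2O converts it into the methyl ester 30.

**Further compounds**

F1 | step 16 | 1,2-dichloroethenyl ether of 18 | C1=C[C@H]2O[C@]1(c1c(OC(Cl)=CCl)cccc1O[Si]3(C(C)C)C(C)C)c1c(O3)cc(C)c(OCCC(C)(C)O[Si](CC)(CC)CC)c12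
F2 | step 16 | lithium aryloxyacetylide from F1 | C1=C[C@H]2O[C@]1(c1c(OC#C[Li])cccc1O[Si]3(C(C)C)C(C)C)c1c(O3)cc(C)c(OCCC(C)(C)O[Si](CC)(CC)CC)c12
F3 | step 16 | 4-formyl-3,5-dihydroxyphenyl trifluoromethanesulfonate | O=Cc1c(O)cc(OS(=O)(=O)C(F)(F)F)cc1O
F4 | step 16 | 2,6-dihydroxy-4-(hydroxymethyl)benzaldehyde | O=Cc1c(O)cc(CO)cc1O
F5 | step 16 | 2,6-bis[(tert-butyldimethylsilyl)oxy]-4-{[(tert-butyldimethylsilyl)oxy]methyl}benzaldehyde | O=Cc1c(O[Si](C)(C)C(C)(C)C)cc(CO[Si](C)(C)C(C)(C)C)cc1O[Si](C)(C)C(C)(C)C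
F6 | step 16 | propargylic alcohol from F2 and F5 (carbinol centre as a mixture) | C1=C[C@H]2O[C@]1(c1c(OC#CC(O)c3c(O[Si](C)(C)C(C)(C)C)cc(CO[Si](C)(C)C(C)(C)C)cc3O[Si](C)(C)C(C)(C)C)cccc1O[Si]3(C(C)C)C(C)C)c1c(O3)cc(C)c(OCCC(C)(C)O[Si](CC)(CC)CC)c12
F7 | step 16 | aryloxy ynone from F6 | C1=C[C@H]2O[C@]1(c1c(OC#CC(=O)c3c(O[Si](C)(C)C(C)(C)C)cc(CO[Si](C)(C)C(C)(C)C)cc3O[Si](C)(C)C(C)(C)C)cccc1O[Si]3(C(C)C)C(C)C)c1c(O3)cc(C)c(OCCC(C)(C)O[Si](CC)(CC)CC)c12
F8 | step 16 | Pauson–Khand product: exo-fused 2-aroyl-3-aryloxycyclopentenone with the aryloxy oxygen still tethered to the C1 aryl ring | O=C1C(C(=O)c2c(O[Si](C)(C)C(C)(C)C)cc(CO[Si](C)(C)C(C)(C)C)cc2O[Si](C)(C)C(C)(C)C)=C2Oc3cccc(O[Si]4(C(C)C)C(C)C)c3[C@@]5(c6c(O4)cc(C)c(OCCC(C)(C)O[Si](CC)(CC)CC)c6[C@@H]7O5)[C@@H]2[C@@H]17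
F9 | step 7 | tert-butyldimethylsilyl ether of 8 | Cc1cc(O[Si](C)(C)C(C)(C)C)c(Br)cc1OCCC(C)(C)O[Si](CC)(CC)CC
F10 | step 7 | 2-{2,6-bis[(tert-butyldimethylsilyl)oxy]phenyl}furan | CC(C)(C)[Si](C)(C)Oc1cccc(O[Si](C)(C)C(C)(C)C)c1-c1ccco1
F11 | step 7 | untethered cycloadduct, aryl bridgehead next to the silyloxy-bearing ring carbon (racemic) | C1=C[C@H]2O[C@]1(c1c(O[Si](C)(C)C(C)(C)C)cccc1O[Si](C)(C)C(C)(C)C)c1c(O[Si](C)(C)C(C)(C)C)cc(C)c(OCCC(C)(C)O[Si](CC)(CC)CC)c12
F12 | step 7 | regioisomeric cycloadduct, aryl bridgehead next to the alkoxy-bearing ring carbon (racemic) | C1=C[C@H]2O[C@]1(c1c(O[Si](C)(C)C(C)(C)C)cccc1O[Si](C)(C)C(C)(C)C)c1c(OCCC(C)(C)O[Si](CC)(CC)CC)c(C)cc(O[Si](C)(C)C(C)(C)C)c12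
F13 | step 7 | triol from F11 (racemic) | C1=C[C@H]2O[C@]1(c1c(O)cccc1O)c1c(O)cc(C)c(OCCC(C)(C)O[Si](CC)(CC)CC)c12
F14 | step 18 | tris(methylthio)methyl carbinol from 27 | CSC(SC)(SC)[C@@]1(O)c2c(oc3cc(CO[Si](C)(C)C(C)(C)C)cc(O[Si](C)(C)C(C)(C)C)c3c2=O)[C@H]2[C@@H]1[C@H]1O[C@]2(c2c(O)cccc2O[Si]3(C(C)C)C(C)C)c2c(O3)cc(C)c(OCCC(C)(C)O[Si](CC)(CC)CC)c21
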